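**Retrosynthetic overview** (cyclohex-2-en-1-one numbering: C1 = C=O, C2 carries the exocyclic C7H2O, C4 = CH–O, C5 = CH–i-Pr, C6 = CH–OH; the same labels are used for the open-chain precursors)

1. Target ⇐ C6-O-silylated C4/C7 diol + two tigloyl chloride units; both esters go on last and the C6 hydroxyl is unmasked in the final step.
2. The only ring is closed in step 7 at the C1–C6 bond: the cyclohexenone acyloin ⇐ an acyclic (Z)-hex-2-enedial by NHC-catalysed intramolecular cross-benzoin, which also sets C6 and the ketone/carbinol pattern.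
3. Enabling feature: in the six-membered ring the ketone carbon C1, conjugated with the ring alkene C2=C3, is bonded directly to the carbinol carbon C6 (H, OH). This α-hydroxy enone is the benzoin adduct of an enal carbonyl and an aliphatic aldehyde, held within reach by the (Z)-alkene and the C4–C5 tether.
4. (Z)-Enedial ⇐ (Z)-iodoalkene (Pd formylation gives C1, oxidative unmasking gives C6) ⇐ propargylic diol by hydroxyl-directed trans-hydroalumination/iodination, which fixes the alkene geometry.
5. Propargylic diol ⇐ 4-silyloxybut-2-ynal + 3-methylbutanal by one amine-catalysed anti-aldol, the only catalyst-controlled stereo-event (C4 and C5).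

Key step: step 7

Remark: 4-((tert-butyldimethylsilyl)oxy)but-2-yn-1-ol, 3-methylbutanal and (E)-2-methylbut-2-enoyl chloride are taken as commercial starting materials.

**Step 1**
Reactants: 1 4-((tert-butyldimethylsilyl)oxy)but-2-yn-1-ol
Product: 2 4-((tert-butyldimethylsilyl)oxy)but-2-ynal
Conditions: MnO2 (activated, excess), CH2Cl2, rt
Reagents that add atoms: none
Why: Activated MnO2 oxidises the propargylic alcohol chemoselectively to the non-enolisable ynal and leaves the silyl ether untouched (heterogeneous MnO2 oxidation of an activated alcohol).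

**Step 2**
Reactants: 2 4-((tert-butyldimethylsilyl)oxy)but-2-ynal; 3 3-methylbutanal
Product: 5 (2R,3R)-6-((tert-butyldimethylsilyl)oxy)-2-isopropylhex-4-yne-1,3-diol, via anti-aldol aldehyde 4 (not isolated)
Conditions: (S)-α,α-bis[3,5-bis(trifluoromethyl)phenyl]-2-pyrrolidinemethanol (20 mol%), 3 (1.5 equiv), 1,4-dioxane, 4 °C → rt; then NaBH4, MeOH, 0 °C
Reagents that add atoms: none
Why: The secondary amine converts 3 into its (E)-enamine, which adds to the re face of the hydrogen-bond-activated, non-enolisable ynal in a proline-type anti-selective transition state (amine-catalysed direct cross-aldol of aldehydes), so that the carbinol centre and the isopropyl-bearing centre are set together by the (S)-catalyst, and NaBH4 traps the labile β-hydroxy aldehyde as the diol.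

**Step 3**
Reactants: 5 (2R,3R)-6-((tert-butyldimethylsilyl)oxy)-2-isopropylhex-4-yne-1,3-diol
Product: 7 (2R,3R,4Z)-6-((tert-butyldimethylsilyl)oxy)-5-iodo-2-isopropylhex-4-ene-1,3-diol, via cyclic alkenylaluminate 6 (not isolated)
Conditions: NaAlH2(OCH2CH2OMe)2, THF, 0 °C → rt; EtOAc; then I2, THF, −78 → 0 °C
Reagents that add atoms: iodine (I2), II
Why: The propargylic alkoxide directs trans-hydroalumination, hydride going to the alkyne carbon next to the carbinol and aluminium to the distal carbon inside a five-membered chelate, and iodine cleaves the C–Al bond with retention to give the (Z)-iodoalkene with iodine cis to the carbinol carbon (alkoxide-directed hydroalumination–iodination of a propargylic alcohol), the two stereocentres being untouched.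

**Step 4**
Reactants: 7 (2R,3R,4Z)-6-((tert-butyldimethylsilyl)oxy)-5-iodo-2-isopropylhex-4-ene-1,3-diol
Product: 8 (2R,3R,4Z)-6-((tert-butyldimethylsilyl)oxy)-5-iodo-2-isopropyl-1,3-bis((triethylsilyl)oxy)hex-4-ene
Conditions: TESCl, imidazole, DMAP (cat.), DMF, 0 °C → rt
Reagents that add atoms: chlorotriethylsilane (TESCl), CC[Si](Cl)(CC)CC
Why: Routine silylation of both hydroxyls (silyl ether formation) prevents lactonisation of the cis-disposed secondary hydroxyl in the next step, gives a poor leaving group at C4 for the key step and provides a primary TES ether that step 6 converts directly into the aldehyde.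

**Step 5**
Reactants: 8 (2R,3R,4Z)-6-((tert-butyldimethylsilyl)oxy)-5-iodo-2-isopropyl-1,3-bis((triethylsilyl)oxy)hex-4-ene
Product: 9 (2Z,4S,5R)-2-(((tert-butyldimethylsilyl)oxy)methyl)-5-isopropyl-4,6-bis((triethylsilyl)oxy)hex-2-enal
Conditions: Pd(PPh3)4 (5 mol%), CO (1 atm), Bu3SnH (slow addition), THF, 50 °C
Reagents that add atoms: carbon monoxide, [C-]#[O+]
Why: Oxidative addition of the alkenyl iodide to Pd, CO insertion and hydride transfer from Bu3SnH to the acyl–Pd species (Pd-catalysed reductive carbonylation, i.e. formylation of an alkenyl halide) replace iodine by CHO with retention of the alkene geometry, which gives the otherwise disfavoured (Z)-enal.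

**Step 6**
Reactants: 9 (2Z,4S,5R)-2-(((tert-butyldimethylsilyl)oxy)methyl)-5-isopropyl-4,6-bis((triethylsilyl)oxy)hex-2-enal
Product: 10 (2Z,4S,5S)-2-(((tert-butyldimethylsilyl)oxy)methyl)-5-isopropyl-4-((triethylsilyl)oxy)hex-2-enedial
Conditions: (COCl)2, DMSO, CH2Cl2, −78 → −40 °C; then Et3N, −78 → 0 °C
Reagents that add atoms: none
Why: Under Swern conditions with excess chlorodimethylsulfonium chloride a primary triethylsilyl ether is converted directly into the aldehyde, whereas the secondary TES ether, the primary TBS ether and the enal do not react (Swern oxidation used as oxidative desilylation of a primary TES ether), and the amine quench at low temperature should leave the α-stereocentre intact.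

**Step 7**
Reactants: 10 (2Z,4S,5S)-2-(((tert-butyldimethylsilyl)oxy)methyl)-5-isopropyl-4-((triethylsilyl)oxy)hex-2-enedial
Product: 11 (4S,5R,6R)-2-(((tert-butyldimethylsilyl)oxy)methyl)-6-hydroxy-5-isopropyl-4-((triethylsilyl)oxy)cyclohex-2-en-1-one
Conditions: 2-(pentafluorophenyl)-6,7-dihydro-5H-pyrrolo[2,1-c][1,2,4]triazol-2-ium tetrafluoroborate (15 mol%), i-Pr2NEt (15 mol%), CH2Cl2 (0.02 M), rt
Reagents that add atoms: none
Why: Proposed new method: the triazolylidene adds to the enal carbonyl of 10, proton transfer gives the conjugated Breslow (acyl-anion) intermediate, its carbinol carbon attacks the tethered aliphatic aldehyde, and collapse of the adduct releases the carbene and the α-hydroxy enone; the closest known reaction types are the NHC-catalysed intramolecular crossed benzoin cyclisation of dialdehydes and keto-aldehydes to six-membered acyloins and the acyl-anion reactivity of 2-substituted enals, whereas an enal donor in an aldehyde–aldehyde ring closure is without direct precedent. The cyclohexenone ring closes in a 6-exo-trig mode (acyl-anion carbon onto the C=O of the second aldehyde), which is geometrically possible only because the (Z)-alkene holds both formyl groups on the same side. The new stereocentre C6 is set by substrate control with an achiral catalyst: in the half-chair transition state the isopropyl group sits pseudo-equatorial and the cis OSiEt3 group pseudo-axial, so the aldehyde oxygen takes the equatorial site to avoid a 1,3-diaxial clash and ends trans to isopropyl, and reversibility of the benzoin step lets the same trans-diequatorial, thermodynamically preferred epimer accumulate. The step needs chemoselectivity (enal as acyl donor, aliphatic aldehyde as acceptor), which the substrate secures because the conjugated Breslow intermediate is the more stabilised one, the α-branched aliphatic aldehyde is the better electrophile and the conjugated enone is the thermodynamic sink of the reversible manifold. Homoenolate reactivity is suppressed because bonding from the β-carbon would give a four-membered ring, and elimination is avoided because the oxygens γ to the enal and β to the aliphatic aldehyde are silyl ethers (poor leaving groups) and only a weakly basic triazolium/amine system is used.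

**Step 8**
Reactants: 11 (4S,5R,6R)-2-(((tert-butyldimethylsilyl)oxy)methyl)-6-hydroxy-5-isopropyl-4-((triethylsilyl)oxy)cyclohex-2-en-1-one
Product: 12 (4S,5S,6R)-6-((tert-butyldimethylsilyl)oxy)-2-(((tert-butyldimethylsilyl)oxy)methyl)-5-isopropyl-4-((triethylsilyl)oxy)cyclohex-2-en-1-one
Conditions: TBSOTf, 2,6-lutidine, CH2Cl2, −78 °C
Reagents that add atoms: tert-butyldimethylsilyl trifluoromethanesulfonate (TBSOTf), CC(C)(C)[Si](C)(C)OS(=O)(=O)C(F)(F)F
Why: Low-temperature O-silylation with TBSOTf/2,6-lutidine (silyl ether formation) masks the α-ketol hydroxyl, the one hydroxyl that must remain free in the target, faster than the enone is enol-silylated.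

**Step 9**
Reactants: 12 (4S,5S,6R)-6-((tert-butyldimethylsilyl)oxy)-2-(((tert-butyldimethylsilyl)oxy)methyl)-5-isopropyl-4-((triethylsilyl)oxy)cyclohex-2-en-1-one
Product: 13 (4S,5S,6R)-6-((tert-butyldimethylsilyl)oxy)-4-hydroxy-2-(hydroxymethyl)-5-isopropylcyclohex-2-en-1-one
Conditions: HF·pyridine, pyridine, THF, 0 °C
Reagents that add atoms: none
Why: Pyridine-buffered HF·pyridine cleaves the secondary TES ether and the primary allylic TBS ether much faster than the hindered secondary TBS ether flanked by the isopropyl group and the carbonyl (rate-differentiated fluoride desilylation), and the acidic medium does not epimerise the α-ketol centre.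

**Step 10**
Reactants: 13 (4S,5S,6R)-6-((tert-butyldimethylsilyl)oxy)-4-hydroxy-2-(hydroxymethyl)-5-isopropylcyclohex-2-en-1-one; 14 (E)-2-methylbut-2-enoyl chloride (tigloyl chloride)
Product: 15 ((3S,4S,5R)-5-((tert-butyldimethylsilyl)oxy)-4-isopropyl-3-(((E)-2-methylbut-2-enoyl)oxy)-6-oxocyclohex-1-en-1-yl)methyl (E)-2-methylbut-2-enoate
Conditions: 14 (3 equiv), pyridine, DMAP (cat.), CH2Cl2, 0 °C → rt
Reagents that add atoms: (E)-2-methylbut-2-enoyl chloride (14), C/C=C(\C)C(Cl)=O
Why: DMAP-catalysed acylation by the acid chloride (nucleophilic-catalysis esterification) esterifies the primary and the secondary allylic hydroxyl, and the (E)-configured tigloyl group, being the stable isomer, is transferred unchanged.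

**Step 11**
Reactants: 15 ((3S,4S,5R)-5-((tert-butyldimethylsilyl)oxy)-4-isopropyl-3-(((E)-2-methylbut-2-enoyl)oxy)-6-oxocyclohex-1-en-1-yl)methyl (E)-2-methylbut-2-enoate
Product: 16 ((3S,4R,5R)-5-hydroxy-4-isopropyl-3-(((E)-2-methylbut-2-enoyl)oxy)-6-oxocyclohex-1-en-1-yl)methyl (E)-2-methylbut-2-enoate
Conditions: HF·pyridine, THF, 0 °C → rt
Reagents that add atoms: none
Why: Fluoride-mediated cleavage of the last silyl ether with HF·pyridine (acidic desilylation) is chosen because the target is base-sensitive (γ-deprotonation of the enone would expel the allylic tiglate), while the two tiglates and all three stereocentres are inert to it.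

**Compound list**

1 | 4-((tert-butyldimethylsilyl)oxy)but-2-yn-1-ol | CC(C)(C)[Si](C)(C)OCC#CCO | starting material
2 | 4-((tert-butyldimethylsilyl)oxy)but-2-ynal | CC(C)(C)[Si](C)(C)OCC#CC=O | intermediate
3 | 3-methylbutanal | CC(C)CC=O | starting material
4 | (2S,3R)-6-((tert-butyldimethylsilyl)oxy)-3-hydroxy-2-isopropylhex-4-ynal (anti-aldol aldehyde) | CC(C)(C)[Si](C)(C)OCC#C[C@H](O)[C@H](C(C)C)C=O | intermediate
5 | (2R,3R)-6-((tert-butyldimethylsilyl)oxy)-2-isopropylhex-4-yne-1,3-diol | CC(C)(C)[Si](C)(C)OCC#C[C@H](O)[C@H](C(C)C)CO | intermediate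
6 | cyclic alkenylaluminate of 5, drawn as the monomeric disodium salt (Al on the alkene carbon distal to the carbinol, chelated by the secondary alkoxide, two 2-methoxyethoxy ligands; primary alkoxide as sodium salt) | CC(C)(C)[Si](C)(C)OCC1=C[C@H](O[Al-]1(OCCOC)OCCOC)[C@H](C(C)C)C[O-].[Na+].[Na+] | intermediate
7 | (2R,3R,4Z)-6-((tert-butyldimethylsilyl)oxy)-5-iodo-2-isopropylhex-4-ene-1,3-diol | CC(C)(C)[Si](C)(C)OC/C(I)=C/[C@H](O)[C@H](C(C)C)CO | intermediate
8 | (2R,3R,4Z)-6-((tert-butyldimethylsilyl)oxy)-5-iodo-2-isopropyl-1,3-bis((triethylsilyl)oxy)hex-4-ene | CC(C)(C)[Si](C)(C)OC/C(I)=C/[C@H](O[Si](CC)(CC)CC)[C@H](C(C)C)CO[Si](CC)(CC)CC | intermediate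
9 | (2Z,4S,5R)-2-(((tert-butyldimethylsilyl)oxy)methyl)-5-isopropyl-4,6-bis((triethylsilyl)oxy)hex-2-enal | CC(C)(C)[Si](C)(C)OC/C(C=O)=C/[C@H](O[Si](CC)(CC)CC)[C@H](C(C)C)CO[Si](CC)(CC)CC | intermediate
10 | (2Z,4S,5S)-2-(((tert-butyldimethylsilyl)oxy)methyl)-5-isopropyl-4-((triethylsilyl)oxy)hex-2-enedial | CC(C)(C)[Si](C)(C)OC/C(C=O)=C/[C@H](O[Si](CC)(CC)CC)[C@H](C(C)C)C=O | intermediate
11 | (4S,5R,6R)-2-(((tert-butyldimethylsilyl)oxy)methyl)-6-hydroxy-5-isopropyl-4-((triethylsilyl)oxy)cyclohex-2-en-1-one | CC(C)(C)[Si](C)(C)OCC1=C[C@H](O[Si](CC)(CC)CC)[C@H](C(C)C)[C@@H](O)C1=O | intermediate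
12 | (4S,5S,6R)-6-((tert-butyldimethylsilyl)oxy)-2-(((tert-butyldimethylsilyl)oxy)methyl)-5-isopropyl-4-((triethylsilyl)oxy)cyclohex-2-en-1-one | CC(C)(C)[Si](C)(C)OCC1=C[C@H](O[Si](CC)(CC)CC)[C@H](C(C)C)[C@@H](O[Si](C)(C)C(C)(C)C)C1=O | intermediate
13 | (4S,5S,6R)-6-((tert-butyldimethylsilyl)oxy)-4-hydroxy-2-(hydroxymethyl)-5-isopropylcyclohex-2-en-1-one | OCC1=C[C@H](O)[C@H](C(C)C)[C@@H](O[Si](C)(C)C(C)(C)C)C1=O | intermediate
14 | (E)-2-methylbut-2-enoyl chloride (tigloyl chloride) | C/C=C(\C)C(Cl)=O | starting material
15 | ((3S,4S,5R)-5-((tert-butyldimethylsilyl)oxy)-4-isopropyl-3-(((E)-2-methylbut-2-enoyl)oxy)-6-oxocyclohex-1-en-1-yl)methyl (E)-2-methylbut-2-enoate | C/C=C(\C)C(=O)OCC1=C[C@H](OC(=O)/C(C)=C/C)[C@H](C(C)C)[C@@H](O[Si](C)(C)C(C)(C)C)C1=O | intermediate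
16 | ((3S,4R,5R)-5-hydroxy-4-isopropyl-3-(((E)-2-methylbut-2-enoyl)oxy)-6-oxocyclohex-1-en-1-yl)methyl (E)-2-methylbut-2-enoate | C/C=C(\C)C(=O)OCC1=C[C@H](OC(=O)/C(C)=C/C)[C@H](C(C)C)[C@@H](O)C1=O | target

**Step count and risks**

Total step count: 11. Longest linear sequence: 11 steps (1 → 16).

Steps most likely to fail:

Step 7 (Proposed new method). What may go wrong: the enal-derived Breslow intermediate may be diverted (β-protonation to a saturated acyl azolium, loss of the γ-silyloxy group), the carbene may engage the aliphatic aldehyde first, and the amine may epimerise or eliminate at the α-branched β-silyloxy aldehyde before the ring closes. Fallback with known chemistry on the same bond: setting out from 10, a low-valent titanium pinacol cyclisation (TiCl3(DME)1.5, Zn–Cu couple, DME, rt), a reaction type established for dialdehydes including enal partners, should give the ring as the vicinal diol 3-(((tert-butyldimethylsilyl)oxy)methyl)-6-isopropyl-5-((triethylsilyl)oxy)cyclohex-3-ene-1,2-diol F1. MnO2 in CH2Cl2 should then oxidise only the allylic hydroxyl, and a C6 epimer, if present, would be equilibrated to the trans isomer with catalytic DBU, so that the sequence comes back to the route at 11.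

Step 2. What may go wrong: sluggish enamine formation from the β-branched donor, self-aldolisation of 3 and conjugate addition of the amine to the ynal, with erosion of anti- and enantioselectivity. Fallback with auxiliary control: setting out from 2, the donor is bound to an oxazolidinone. (R)-4-Benzyloxazolidin-2-one is N-acylated (n-BuLi, 3-methylbutanoyl chloride, THF, −78 °C) to (R)-4-benzyl-3-(3-methylbutanoyl)oxazolidin-2-one F2. The MgCl2-catalysed anti-aldol addition to 2 (MgCl2 10 mol%, Et3N, Me3SiCl, EtOAc, rt), which runs through the chelated (Z)-enolate and accepts non-enolisable unsaturated aldehydes, should give the O-trimethylsilyl anti-aldol imide F3. TFA in MeOH frees the carbinol to the anti-aldol imide F4, and LiBH4 (THF, MeOH, 0 °C) removes the auxiliary reductively, so that the sequence comes back to the route at 5.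

Step 5. What may go wrong: hydride transfer to the alkenyl–Pd species before CO insertion (protodeiodination) and isomerisation of the (Z)-enal. Fallback using the hydroxyl as internal nucleophile: setting out from 7, carbonylative lactonisation (PdCl2(PPh3)2, CO 1 atm, i-Pr2NEt, THF, 50 °C) should give the butenolide 3-(((tert-butyldimethylsilyl)oxy)methyl)-5-(1-hydroxy-3-methylbutan-2-yl)furan-2(5H)-one F5, whose ring locks the alkene geometry. i-Bu2AlH (excess, CH2Cl2, −78 → 0 °C) reduces the lactone to the ene-triol F6, TESCl/imidazole gives the tris(triethylsilyl) ether F7, and the Swern conditions of step 6 with a larger excess of reagent oxidise both primary TES ethers, so that the sequence comes back to the route at 10.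

**Further compounds**

F1 | step 7 | (1R,2RS,5S,6R)-3-(((tert-butyldimethylsilyl)oxy)methyl)-6-isopropyl-5-((triethylsilyl)oxy)cyclohex-3-ene-1,2-diol | CC(C)(C)[Si](C)(C)OCC1=C[C@H](O[Si](CC)(CC)CC)[C@H](C(C)C)[C@@H](O)C1O
F2 | step 2 | (R)-4-benzyl-3-(3-methylbutanoyl)oxazolidin-2-one | CC(C)CC(=O)N1[C@H](Cc2ccccc2)COC1=O
F3 | step 2 | (R)-4-benzyl-3-((2S,3R)-6-((tert-butyldimethylsilyl)oxy)-2-isopropyl-3-((trimethylsilyl)oxy)hex-4-ynoyl)oxazolidin-2-one | CC(C)(C)[Si](C)(C)OCC#C[C@H](O[Si](C)(C)C)[C@H](C(C)C)C(=O)N1[C@H](Cc2ccccc2)COC1=O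
F4 | step 2 | (R)-4-benzyl-3-((2S,3R)-6-((tert-butyldimethylsilyl)oxy)-3-hydroxy-2-isopropylhex-4-ynoyl)oxazolidin-2-one | CC(C)(C)[Si](C)(C)OCC#C[C@H](O)[C@H](C(C)C)C(=O)N1[C@H](Cc2ccccc2)COC1=O
F5 | step 5 | (S)-3-(((tert-butyldimethylsilyl)oxy)methyl)-5-((R)-1-hydroxy-3-methylbutan-2-yl)furan-2(5H)-one | CC(C)(C)[Si](C)(C)OCC1=C[C@@H]([C@H](C(C)C)CO)OC1=O
F6 | step 5 | (2E,4S,5R)-2-(((tert-butyldimethylsilyl)oxy)methyl)-5-isopropylhex-2-ene-1,4,6-triol | CC(C)(C)[Si](C)(C)OC/C(CO)=C/[C@H](O)[C@H](C(C)C)CO
F7 | step 5 | (2E,4S,5R)-1-((tert-butyldimethylsilyl)oxy)-5-isopropyl-4,6-bis((triethylsilyl)oxy)-2-(((triethylsilyl)oxy)methyl)hex-2-ene | CC(C)(C)[Si](C)(C)OC/C(CO[Si](CC)(CC)CC)=C/[C@H](O[Si](CC)(CC)CC)[C@H](C(C)C)CO[Si](CC)(CC)CC
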